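**Strategy.** Everything rests on reading C4 of the top epicatechin unit as a masked aldehyde carbon that is arylated twice: by C4a of its own ring A and by C8 of ring A of the next unit. The precursors are the benzyl-protected lower trimer (from catechin and epicatechin) and an open-chain aryl ether acetal whose C2 and C3 centres come from a catalytic asymmetric cis-epoxidation and an SN2 opening by the ring A phenol. One Lewis acid operation ionises the acetal, closes ring C (O1, C2, C3, C4, C4a, C8a) by Friedel–Crafts attack, re-ionises C4 and joins it to the trimer on the β face. Hydrogenolysis finishes.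

Key step: step 10

Remark: the target is read as epicatechin-(4β→8)-epicatechin-(4β→8)-epicatechin-(4β→8)-catechin with all units 2R; all starting materials are taken as commercially available.

Step 1
Reactants: 1 (+)-catechin
Product: 2 5,7,3',4'-tetra-O-benzyl-(+)-catechin
Conditions: BnBr (4.4 equiv), K2CO3, DMF, 0 °C to rt
Reagents that add atoms: benzyl bromide, BrCc1ccccc1
Why: Williamson etherification in which K2CO3 deprotonates only the four phenols, so the aliphatic 3-OH stays free and no stereocentre is touched.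

Step 2
Reactants: 3 (−)-epicatechin
Product: 4 5,7,3',4'-tetra-O-benzyl-(−)-epicatechin
Conditions: BnBr (4.4 equiv), K2CO3, DMF, 0 °C to rt
Reagents that add atoms: benzyl bromide, BrCc1ccccc1
Why: the same phenol-selective Williamson etherification as in step 1, with no stereocentre touched.

Step 3
Reactants: 4 5,7,3',4'-tetra-O-benzyl-(−)-epicatechin
Product: 5 4β-(2-ethoxyethoxy)-5,7,3',4'-tetra-O-benzylepicatechin (2R,3R,4S; 2,3-cis, 3,4-trans)
Conditions: DDQ (2 equiv), 2-ethoxyethanol (5 equiv), CH2Cl2, rt
Reagents that add atoms: 2-ethoxyethanol, CCOCCO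
Why: benzylic oxidation by hydride abstraction with DDQ at C4 (activated by O1 and the 5,7-dibenzyloxy ring A) should give a cation that the alcohol traps on the β face, anti to the 2-aryl and 3-OH groups, which sets C4.

Step 4
Reactants: 5 4β-(2-ethoxyethoxy)-5,7,3',4'-tetra-O-benzylepicatechin; 2 5,7,3',4'-tetra-O-benzyl-(+)-catechin (4 equiv, excess recovered)
Product: 6 octa-O-benzyl epicatechin-(4β→8)-catechin
Conditions: TMSOTf (0.1 equiv), CH2Cl2, −78 °C; aq. NaHCO3
Reagents that add atoms: none
Why: Friedel–Crafts alkylation in which TMSOTf ionises the C4 ether of 5 and the flavan-4-yl cation is attacked by C8 of 2 from the β face, anti to the 3-OH and 2-aryl groups, which sets the 4β→8 bond, while the excess of 2 suppresses oligomerisation.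

Step 5
Reactants: 5 4β-(2-ethoxyethoxy)-5,7,3',4'-tetra-O-benzylepicatechin; 6 octa-O-benzyl epicatechin-(4β→8)-catechin (3 equiv, excess recovered)
Product: 7 dodeca-O-benzyl epicatechin-(4β→8)-epicatechin-(4β→8)-catechin
Conditions: TMSOTf (0.1 equiv), CH2Cl2, −78 °C; aq. NaHCO3
Reagents that add atoms: none
Why: the same Friedel–Crafts coupling, in which the cation from 5 should be captured on its β face by C8 of the upper unit of 6, the only free C8 position (the free C6 positions lie between two benzyloxy groups), which sets the new C4 centre 3,4-trans.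

Step 6
Reactants: 8 4-bromo-1,2-bis(benzyloxy)benzene; 9 3,3-diethoxyprop-1-yne
Product: 10 1,2-bis(benzyloxy)-4-(3,3-diethoxyprop-1-yn-1-yl)benzene
Conditions: PdCl2(PPh3)2 (3 mol %), CuI (5 mol %), Et3N, DMF, 80 °C
Reagents that add atoms: none
Why: Sonogashira coupling of an aryl bromide with a terminal alkyne, to which the acetal and benzyl ethers are inert and in which no stereocentre is formed.

Step 7
Reactants: 10 1,2-bis(benzyloxy)-4-(3,3-diethoxyprop-1-yn-1-yl)benzene
Product: 11 (Z)-1,2-bis(benzyloxy)-4-(3,3-diethoxyprop-1-en-1-yl)benzene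
Conditions: H2 (1 atm), Pd/CaCO3 poisoned with Pb(OAc)2, quinoline, EtOAc, rt
Reagents that add atoms: none
Why: Lindlar semihydrogenation adds hydrogen syn to the alkyne to give the Z alkene, and the poisoned catalyst should spare the benzyl ethers and the alkene.

Step 8
Reactants: 11 (Z)-1,2-bis(benzyloxy)-4-(3,3-diethoxyprop-1-en-1-yl)benzene
Product: 12 (2S,3S)-2-[3,4-bis(benzyloxy)phenyl]-3-(diethoxymethyl)oxirane (cis)
Conditions: (S,S)-N,N'-bis(3,5-di-tert-butylsalicylidene)-1,2-cyclohexanediaminomanganese chloride (5 mol %), 4-phenylpyridine N-oxide (0.2 equiv), aq. NaOCl (pH 11.3), CH2Cl2, 0 °C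
Reagents that add atoms: sodium hypochlorite, [Na+].[O-]Cl
Why: Jacobsen–Katsuki epoxidation, for which cis-β-substituted styrenes are the best substrate class, should set both oxirane centres by catalyst control (the (S,S) complex gives the benzylic S centre, as with indene and cis-β-methylstyrene), and the basic two-phase medium preserves the acetal and the acid-labile epoxide.

Step 9
Reactants: 12 (2S,3S)-2-[3,4-bis(benzyloxy)phenyl]-3-(diethoxymethyl)oxirane; 13 3,5-bis(benzyloxy)phenol
Product: 14 (2S,3R)-3-[3,5-bis(benzyloxy)phenoxy]-3-[3,4-bis(benzyloxy)phenyl]-1,1-diethoxypropan-2-ol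
Conditions: Cs2CO3 (0.3 equiv), DMF, 70 °C
Reagents that add atoms: none
Why: SN2 opening of the epoxide by the phenoxide at the benzylic carbon (the other carbon is deactivated by the adjacent acetal) with inversion should turn the cis-epoxide into the ether with the 2,3-cis relationship of epicatechin, the carbinol centre being carried over unchanged.

Step 10
Reactants: 14 (2S,3R)-3-[3,5-bis(benzyloxy)phenoxy]-3-[3,4-bis(benzyloxy)phenyl]-1,1-diethoxypropan-2-ol; 7 dodeca-O-benzyl epicatechin-(4β→8)-epicatechin-(4β→8)-catechin (2 equiv, excess recovered)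
Product: 16 hexadeca-O-benzyl epicatechin-(4β→8)-epicatechin-(4β→8)-epicatechin-(4β→8)-catechin, via 4β-ethoxy-tetra-O-benzylepicatechin 15 (not isolated)
Conditions: TMSOTf (0.3 equiv), CH2Cl2, −78 to −40 °C, slow addition of 14 to 7; aq. NaHCO3
Reagents that add atoms: none
Why: TMSOTf ionises the diethyl acetal of 14 to an oxocarbenium ion at C4, which is attacked by an ortho carbon of the 3,5-bis(benzyloxy)phenoxy ring (activated by three oxygen substituents, both ortho positions equivalent) in a 6-exo-trig Friedel–Crafts cyclisation that closes ring C as the 4-ethoxyflavan 15. Compound 15 is a 4-alkoxyflavan of the same kind as 5 and should ionise under the same acid to the C4 cation stabilised by O1 and the 5- and 7-benzyloxy groups, which C8 of the top unit of 7 then captures. The closest known reaction type is the Baeyer-type double Friedel–Crafts arylation of an aldehyde acetal by two arenes, here one intramolecular and one intermolecular, the second half being the flavan-4-yl coupling of steps 4 and 5. C2 and C3 are carried over unchanged from 14, and the new centre C4 is set under substrate control: the 2-aryl and 3-OH groups shield the α face of the cation, so 7 adds to the β face and gives the 3,4-trans (4β→8) bond. The step needs cyclisation before intermolecular capture of the first cation (secured by the tether and the six-membered transition state), capture of the second cation by 7 and not by 14 or 16 (secured by slow addition of 14 to an excess of 7), and attack through C8 of the top unit of 7 (the only free C8 position, the free C6 positions lying between two benzyloxy groups).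

Step 11
Reactants: 16 hexadeca-O-benzyl epicatechin-(4β→8)-epicatechin-(4β→8)-epicatechin-(4β→8)-catechin
Product: 17 epicatechin-(4β→8)-epicatechin-(4β→8)-epicatechin-(4β→8)-catechin (the target)
Conditions: H2 (1 atm), Pd(OH)2/C, THF/MeOH/H2O, rt
Reagents that add atoms: none
Why: hydrogenolysis of the sixteen benzyl ethers under neutral conditions is the standard unmasking of procyanidins and should leave the interflavan bonds, the ring C ether bonds and all stereocentres untouched.

**Compound list**

1 | (+)-catechin, (2R,3S) | Oc1cc(O)c2c(c1)O[C@H](c1ccc(O)c(O)c1)[C@@H](O)C2 | starting material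
2 | 5,7,3',4'-tetra-O-benzyl-(+)-catechin, (2R,3S) | c1ccccc1COc1cc(OCc3ccccc3)c2c(c1)O[C@H](c1ccc(OCc3ccccc3)c(OCc3ccccc3)c1)[C@@H](O)C2 | intermediate
3 | (−)-epicatechin, (2R,3R) | Oc1cc(O)c2c(c1)O[C@H](c1ccc(O)c(O)c1)[C@H](O)C2 | starting material
4 | 5,7,3',4'-tetra-O-benzyl-(−)-epicatechin, (2R,3R) | c1ccccc1COc1cc(OCc3ccccc3)c2c(c1)O[C@H](c1ccc(OCc3ccccc3)c(OCc3ccccc3)c1)[C@H](O)C2 | intermediate
5 | 4β-(2-ethoxyethoxy)-5,7,3',4'-tetra-O-benzylepicatechin, (2R,3R,4S) | c1ccccc1COc1cc(OCc3ccccc3)c2c(c1)O[C@H](c1ccc(OCc3ccccc3)c(OCc3ccccc3)c1)[C@H](O)[C@H]2OCCOCC | intermediate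
6 | octa-O-benzyl epicatechin-(4β→8)-catechin, a benzylated procyanidin dimer | c1ccccc1COc1cc(OCc3ccccc3)c2c(c1)O[C@H](c1ccc(OCc3ccccc3)c(OCc3ccccc3)c1)[C@H](O)[C@H]2c1c(OCc3ccccc3)cc(OCc3ccccc3)c2c1O[C@H](c1ccc(OCc3ccccc3)c(OCc3ccccc3)c1)[C@@H](O)C2 | intermediate
7 | dodeca-O-benzyl epicatechin-(4β→8)-epicatechin-(4β→8)-catechin, a benzylated procyanidin trimer | c1ccccc1COc1cc(OCc3ccccc3)c2c(c1)O[C@H](c1ccc(OCc3ccccc3)c(OCc3ccccc3)c1)[C@H](O)[C@H]2c1c(OCc3ccccc3)cc(OCc3ccccc3)c2c1O[C@H](c1ccc(OCc3ccccc3)c(OCc3ccccc3)c1)[C@H](O)[C@H]2c1c(OCc3ccccc3)cc(OCc3ccccc3)c2c1O[C@H](c1ccc(OCc3ccccc3)c(OCc3ccccc3)c1)[C@@H](O)C2 | intermediate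
8 | 4-bromo-1,2-bis(benzyloxy)benzene | Brc1ccc(OCc2ccccc2)c(OCc2ccccc2)c1 | starting material
9 | 3,3-diethoxyprop-1-yne | C#CC(OCC)OCC | starting material
10 | 1,2-bis(benzyloxy)-4-(3,3-diethoxyprop-1-yn-1-yl)benzene | CCOC(OCC)C#Cc1ccc(OCc2ccccc2)c(OCc2ccccc2)c1 | intermediate
11 | (Z)-1,2-bis(benzyloxy)-4-(3,3-diethoxyprop-1-en-1-yl)benzene | CCOC(OCC)/C=C\c1ccc(OCc2ccccc2)c(OCc2ccccc2)c1 | intermediate
12 | (2S,3S)-2-[3,4-bis(benzyloxy)phenyl]-3-(diethoxymethyl)oxirane, cis | CCOC(OCC)[C@H]1O[C@H]1c1ccc(OCc2ccccc2)c(OCc2ccccc2)c1 | intermediate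
13 | 3,5-bis(benzyloxy)phenol | Oc1cc(OCc2ccccc2)cc(OCc2ccccc2)c1 | starting material
14 | (2S,3R)-3-[3,5-bis(benzyloxy)phenoxy]-3-[3,4-bis(benzyloxy)phenyl]-1,1-diethoxypropan-2-ol | c1ccccc1COc1cc(OCc3ccccc3)cc(c1)O[C@H](c1ccc(OCc3ccccc3)c(OCc3ccccc3)c1)[C@H](O)C(OCC)OCC | intermediate
15 | 4β-ethoxy-5,7,3',4'-tetra-O-benzylepicatechin, (2R,3R,4S), drawn as the 3,4-trans epimer (either C4 epimer ionises to the same cation) | c1ccccc1COc1cc(OCc3ccccc3)c2c(c1)O[C@H](c1ccc(OCc3ccccc3)c(OCc3ccccc3)c1)[C@H](O)[C@H]2OCC | intermediate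
16 | hexadeca-O-benzyl epicatechin-(4β→8)-epicatechin-(4β→8)-epicatechin-(4β→8)-catechin | c1ccccc1COc1cc(OCc3ccccc3)c2c(c1)O[C@H](c1ccc(OCc3ccccc3)c(OCc3ccccc3)c1)[C@H](O)[C@H]2c1c(OCc3ccccc3)cc(OCc3ccccc3)c2c1O[C@H](c1ccc(OCc3ccccc3)c(OCc3ccccc3)c1)[C@H](O)[C@H]2c1c(OCc3ccccc3)cc(OCc3ccccc3)c2c1O[C@H](c1ccc(OCc3ccccc3)c(OCc3ccccc3)c1)[C@H](O)[C@H]2c1c(OCc3ccccc3)cc(OCc3ccccc3)c2c1O[C@H](c1ccc(OCc3ccccc3)c(OCc3ccccc3)c1)[C@@H](O)C2 | intermediate
17 | epicatechin-(4β→8)-epicatechin-(4β→8)-epicatechin-(4β→8)-catechin, the procyanidin tetramer of the task | Oc1cc(O)c2c(c1)O[C@H](c1ccc(O)c(O)c1)[C@H](O)[C@H]2c1c(O)cc(O)c2c1O[C@H](c1ccc(O)c(O)c1)[C@H](O)[C@H]2c1c(O)cc(O)c2c1O[C@H](c1ccc(O)c(O)c1)[C@H](O)[C@H]2c1c(O)cc(O)c2c1O[C@H](c1ccc(O)c(O)c1)[C@@H](O)C2 | target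

**Step count and risks**

Total step count: 11. Longest linear sequence: 6 steps (steps 2, 3, 4, 5, 10, 11; the arm through steps 6, 7, 8, 9, 10, 11 is equally long).

Steps most likely to fail:

1. Step 10. The cascade may go astray in four ways: intermolecular capture of the first oxocarbenium ion before ring closure, ionisation of the benzylic aryl ether bond of 14 before ring closure, self-condensation of the cyclised cation with ring A of a second molecule, or acid-induced cleavage and scrambling of the interflavan bonds of 7 while the cyclisation runs. The fallback sets out from 14 and comes back at 16; it separates ring closure from union and changes the activation from oxophilic to thiophilic. Compound 14 would be cyclised alone with BF3·OEt2 in dilute CH2Cl2 containing ethanol at −40 °C, so that the C4 cation is held as the 4-ethoxyflavan 15. Once 14 is consumed, 4-methylbenzenethiol (Cc1ccc(S)cc1) would be added to the same flask and should trap the C4 cation on the β face as 4β-(4-methylphenylthio)-5,7,3',4'-tetra-O-benzylepicatechin F1, a storable compound. F1 and 7 would then be joined with AgBF4 in THF at 0 °C, so that 7 never meets a strong oxophilic acid, to give 16.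

2. Step 8. The oxygen transfer may show poor enantiofacial selectivity, may leak from cis to trans through its stepwise course, and the electron-rich benzylic epoxide may open during isolation. The fallback sets out from 11 and comes back at 14; it replaces catalyst control by a stereospecific racemic epoxidation and a later resolution. Dimethyldioxirane in acetone at 0 °C should transfer oxygen in a concerted way and give the cis-epoxide as the racemate, that is 12 together with its enantiomer (2R,3R)-2-[3,4-bis(benzyloxy)phenyl]-3-(diethoxymethyl)oxirane F2, used crude. Opening with 13 as in step 9 would give 14 together with its enantiomer (2R,3S)-3-[3,5-bis(benzyloxy)phenoxy]-3-[3,4-bis(benzyloxy)phenyl]-1,1-diethoxypropan-2-ol F3, and preparative HPLC on a chiral stationary phase would deliver 14.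

3. Step 9. The opening may suffer from C-alkylation by the ambident phenoxide, from attack at the wrong epoxide carbon, or from ionisation of the benzylic C–O bond with loss of stereospecificity. The fallback sets out from 12 and comes back at 14; it reverses the roles, so that the phenol reacts as an acidic pronucleophile with an activated benzylic alcohol under neutral conditions. CO2 (1 atm) with Bu4NBr (10 mol %) at 60 °C should convert 12 with net retention (bromide opening, then carbonate ring closure, two inversions at the same carbon) into the cis-cyclic carbonate (4S,5S)-4-[3,4-bis(benzyloxy)phenyl]-5-(diethoxymethyl)-1,3-dioxolan-2-one F4. K2CO3 in MeOH at rt would give the erythro diol (1S,2S)-1-[3,4-bis(benzyloxy)phenyl]-3,3-diethoxypropane-1,2-diol F5. Mitsunobu etherification of F5 with 13 (PPh3, DIAD, toluene, 0 °C) should take place at the benzylic hydroxyl with inversion, the hydroxyl next to the acetal being deactivated towards displacement, and return 14.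

**Further compounds**

F1 | step 10 | 4β-(4-methylphenylthio)-5,7,3',4'-tetra-O-benzylepicatechin | c1ccccc1COc1cc(OCc3ccccc3)c2c(c1)O[C@H](c1ccc(OCc3ccccc3)c(OCc3ccccc3)c1)[C@H](O)[C@H]2Sc1ccc(C)cc1
F2 | step 8 | (2R,3R)-2-[3,4-bis(benzyloxy)phenyl]-3-(diethoxymethyl)oxirane, enantiomer of 12 | CCOC(OCC)[C@@H]1O[C@@H]1c1ccc(OCc2ccccc2)c(OCc2ccccc2)c1
F3 | step 8 | (2R,3S)-3-[3,5-bis(benzyloxy)phenoxy]-3-[3,4-bis(benzyloxy)phenyl]-1,1-diethoxypropan-2-ol, enantiomer of 14 | c1ccccc1COc1cc(OCc3ccccc3)cc(c1)O[C@@H](c1ccc(OCc3ccccc3)c(OCc3ccccc3)c1)[C@@H](O)C(OCC)OCC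
F4 | step 9 | (4S,5S)-4-[3,4-bis(benzyloxy)phenyl]-5-(diethoxymethyl)-1,3-dioxolan-2-one | CCOC(OCC)[C@H]1OC(=O)O[C@H]1c1ccc(OCc2ccccc2)c(OCc2ccccc2)c1
F5 | step 9 | (1S,2S)-1-[3,4-bis(benzyloxy)phenyl]-3,3-diethoxypropane-1,2-diol | CCOC(OCC)[C@@H](O)[C@@H](O)c1ccc(OCc2ccccc2)c(OCc2ccccc2)c1
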